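**Plan**

1. Retrosynthesis (briarane locants): epoxide C11–O–C12 → C11=C12; C5=C6 (ring-closing metathesis); butenolide C8=C17 and O7–C19 (phosphonate ester, intramolecular Horner–Wadsworth–Emmons); acyl groups on O2 and O14; C2–C3 (Grignard on a C2 lactol); then C1–C10 and C12–C13 together, back to an acyclic β-keto ester/enal.
2. Enabling feature: C1 lies between two oxygenated carbons (C2, C14), so it can be the α-carbon of a 2-methylacetoacetate whose acetyl group is C13–C14 and whose ester carbon is C2. C10–C11(Me)–C12 is a 2-methyl-enal. C8, which must become a ketone for the butenolide, first carries the hydroxyl that tethers the ester.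
3. Forward: the tethered Michael/aldol condensation closes a temporary δ-lactone (C2–O–C8) and the cyclohexane ring (C1, C10–C14) in one operation. The lactone is then opened at C2, the butenolide is closed, the ten-membered ring is closed by metathesis and the epoxide is made last.
4. Stereochemistry: C7 and C8 from reagent-controlled alkoxyallylboration; C10 and C1 relayed from C8 through the chair-like lactone-forming transition state; C2 by chelation control; C14 by intramolecular hydride delivery from O2 (1,3-anti); C11/C12 by trans-diaxial bromohydrin formation and closure; (5Z) by ring strain.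

Key step: step 5

Remark: locants are briarane numbers: C1 (quaternary, Me-15), C2 (CH–OCOPr), C3, C4, C5(Me-16)=C6, C7 (lactone CH–O), C8=C17(Me-18), C19 (lactone C=O), C9, C10 (ring-fusion CH), C11(Me-20)/C12 (epoxide), C13, C14 (CH–OAc). β is the face of Me-15, and the cyclohexane is taken as a chair with Me-15 axial.

**Route**

Step 1
Reactants: 1 3-[(tert-butyldimethylsilyl)oxy]propanal; 2 allyl 4-methoxybenzyl ether
Product: 5 (3R,4R)-6-[(tert-butyldimethylsilyl)oxy]-3-[(4-methoxybenzyl)oxy]hex-1-en-4-ol, via (Z)-alkoxyallyllithium 3 (not isolated), via (Z)-alkoxyallylborane 4 (not isolated)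
Conditions: 2, s-BuLi, THF, −78 °C; (−)-Ipc2BOMe; BF3·OEt2; 1, −78 °C; NaOH, H2O2
Reagents that add atoms: none
Why: Brown asymmetric alkoxyallylboration through a chair transition state, in which the (Z)-geometry of the allyl unit should give the syn C7/C8 relationship and the (+)-α-pinene-derived isopinocampheyl groups should select the aldehyde face that leads to the (4R) carbinol (future C8) and (3R) ether (C7).

Step 2
Reactants: 5 (3R,4R)-6-[(tert-butyldimethylsilyl)oxy]-3-[(4-methoxybenzyl)oxy]hex-1-en-4-ol; 6 methyl 2-methyl-3-oxobutanoate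
Product: 7 (3R,4R)-6-[(tert-butyldimethylsilyl)oxy]-3-[(4-methoxybenzyl)oxy]hex-1-en-4-yl 2-methyl-3-oxobutanoate
Conditions: DMAP (cat.), toluene, reflux, 4 Å sieves (removal of MeOH)
Reagents that add atoms: none
Why: DMAP-catalysed transesterification of a β-keto ester (acylketene pathway) should acylate the secondary alcohol under neutral conditions that spare the silyl ether, the PMB ether and the vinyl group; the α-carbon of the new ester (future C1) is an epimer mixture that is planarised in step 5.

Step 3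
Reactants: 7 (3R,4R)-6-[(tert-butyldimethylsilyl)oxy]-3-[(4-methoxybenzyl)oxy]hex-1-en-4-yl 2-methyl-3-oxobutanoate
Product: 8 (3R,4R)-6-hydroxy-3-[(4-methoxybenzyl)oxy]hex-1-en-4-yl 2-methyl-3-oxobutanoate
Conditions: HF·pyridine, pyridine, THF, 0 °C
Reagents that add atoms: none
Why: Fluoride cleavage of the primary silyl ether under buffered acidic conditions, chosen so that the neighbouring β-keto ester does not migrate to the new primary hydroxyl.

Step 4
Reactants: 8 (3R,4R)-6-hydroxy-3-[(4-methoxybenzyl)oxy]hex-1-en-4-yl 2-methyl-3-oxobutanoate; 9 2-(triphenylphosphoranylidene)propanal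
Product: 11 (3R,4R,6E)-3-[(4-methoxybenzyl)oxy]-7-methyl-8-oxoocta-1,6-dien-4-yl 2-methyl-3-oxobutanoate, via aldehyde 10 (not isolated)
Conditions: Dess–Martin periodinane, NaHCO3, CH2Cl2, 0 °C; then 9, CH2Cl2, 40 °C
Reagents that add atoms: none
Why: Dess–Martin oxidation followed in the same flask by Wittig olefination with the stabilised α-branched formyl ylide should give the (E)-2-methyl-enal, and the elimination-prone β-acyloxy aldehyde is never stored.

Step 5
Reactants: 11 (3R,4R,6E)-3-[(4-methoxybenzyl)oxy]-7-methyl-8-oxoocta-1,6-dien-4-yl 2-methyl-3-oxobutanoate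
Product: 14 trans-fused enone δ-lactone (5,8a-dimethyl-3-[(1R)-1-(4-methoxybenzyloxy)prop-2-enyl]-3,4,4a,5-tetrahydro-1H-isochromene-1,8(8aH)-dione), via Michael adduct 12 (not isolated), via aldol 13 (not isolated)
Conditions: Cs2CO3 (0.2 equiv), MeCN, 0 °C to rt; then piperidine (0.3 equiv), AcOH (0.6 equiv), 60 °C
Reagents that add atoms: none
Why: Carbonate deprotonates the β-keto ester (far more acidic than the enal γ-CH2) and the cesium enolate adds through C1 to the enal β-carbon C10 (C1–C10 bond), after which the methyl ketone carbon C13 condenses with the liberated C12 aldehyde under amine/acid catalysis (C12–C13 bond, loss of water); the closest known reaction type is the Robinson-type Michael/aldol [3+3] annulation of α-substituted β-keto esters with enals, made intramolecular here by the ester tether. The temporary δ-lactone closes 6-exo-trig and the carbocycle closes 6-(enolendo)-exo-trig. C10 is set by C8, because the C8 side chain and the (E)-enal should both sit equatorial in the chair-like lactone-forming transition state (H-8 and H-10 cis). C1 is set by the chelated Z-enolate, whose acetyl group is syn to the lactone carbonyl and therefore ends equatorial, leaving Me-15 axial and the acetyl trans to C11, so that the aldol can only give the trans-fused bicycle; C11 is not controlled and is removed in step 6. The step needs Michael addition to win over 1,4-elimination of the δ-acyloxy group and over intermolecular reaction, which the acidity gap, the catalytic mild base and the six-membered closure should secure; the aldol regiochemistry is fixed because C1 is quaternary and only C13 can reach C12 in a six-membered ring.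

Step 6
Reactants: 14 trans-fused enone δ-lactone
Product: 16 β,γ-unsaturated keto lactol (1-hydroxy-5,8a-dimethyl-3-[(1R)-1-(4-methoxybenzyloxy)prop-2-enyl]-3,4,4a,7-tetrahydro-1H-isochromen-8(8aH)-one), via potassium dienolate 15 (not isolated)
Conditions: KN(SiMe3)2, THF, −78 °C; i-Bu2AlH, −78 °C; AcOH, −78 °C; aqueous potassium sodium tartrate
Reagents that add atoms: none
Why: γ-Deprotonation to the extended dienolate masks the C14 ketone (enolate protection) while the aluminium hydride reduces the lactone to the lactol, and kinetic α-protonation at C13 on the cold quench should then give the deconjugated C11=C12 enone, which also removes the uncontrolled C11 centre.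

Step 7
Reactants: 16 β,γ-unsaturated keto lactol; 17 4-bromo-2-methylbut-1-ene
Product: 19 dihydroxy ketone (2-[(1S)-1-hydroxy-4-methylpent-4-enyl]-3-[(2R,3R)-2-hydroxy-3-(4-methoxybenzyloxy)pent-4-enyl]-2,4-dimethylcyclohex-4-en-1-one), via Grignard reagent 18 (not isolated)
Conditions: 17, Mg, Et2O (gives 18, 3 equiv); 16, MgBr2·OEt2, CH2Cl2, −78 to −20 °C; AcOH, −78 °C
Reagents that add atoms: none
Why: Chelation-controlled Grignard addition to the open aldehyde form of the lactol: magnesium bridges the C14 and C2 carbonyl oxygens, so the nucleophile should attack the formyl group (faster than the hindered α-quaternary ketone) from the chelate face that carries Me-15 and not ring carbon C10, giving (2S); any enolisation of the ketone only masks it and is reversed by the cold acid quench.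

Step 8
Reactants: 19 dihydroxy ketone
Product: 20 C8 triethylsilyl ether of 19
Conditions: Et3SiCl, imidazole, DMF, −20 °C
Reagents that add atoms: chlorotriethylsilane CC[Si](Cl)(CC)CC
Why: Silyl ether formation should be selective for the C8 hydroxyl because the C2 hydroxyl is neopentylic (next to quaternary C1) and hydrogen-bonded to the ketone.

Step 9
Reactants: 20 C8 triethylsilyl ether
Product: 21 C2 butanoate C14 alcohol (Evans–Tishchenko product)
Conditions: butanal (8 equiv), SmI2 (30 mol%), THF, −10 °C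
Reagents that add atoms: butanal CCCC=O
Why: Evans–Tishchenko reduction, in which the samarium-bound hemiacetal of the C2 hydroxyl and butanal delivers hydride intramolecularly to C14, should give the 1,3-anti (axial, trans to Me-15) alcohol that external hydrides are not expected to give, and at the same time places the butanoate on O2.

Step 10
Reactants: 21 C2 butanoate C14 alcohol
Product: 22 C2 butanoate C14 acetate
Conditions: Ac2O, DMAP, pyridine, CH2Cl2, rt
Reagents that add atoms: acetic anhydride CC(=O)OC(C)=O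
Why: DMAP-catalysed acetylation of the only free hydroxyl (C14) under conditions mild enough to avoid 1,3-acyl migration of the butanoate.

Step 11
Reactants: 22 C2 butanoate C14 acetate
Product: 23 C7 alcohol
Conditions: DDQ, CH2Cl2, pH 7 buffer, 0 °C
Reagents that add atoms: none
Why: Oxidative cleavage of the PMB ether with DDQ under buffered conditions should spare the silyl ether, both esters and the three alkenes.

Step 12
Reactants: 23 C7 alcohol; 24 2-(diethoxyphosphoryl)propanoic acid
Product: 25 C7 phosphonopropanoate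
Conditions: EDC·HCl, DMAP, CH2Cl2, 0 °C to rt
Reagents that add atoms: none
Why: Carbodiimide (Steglich) esterification of the allylic C7 alcohol, run before the ketone is unveiled so that no free α-hydroxy ketone is handled.

Step 13
Reactants: 25 C7 phosphonopropanoate
Product: 26 C8 alcohol
Conditions: HF·pyridine, pyridine, THF, 0 °C
Reagents that add atoms: none
Why: Buffered fluoride cleavage of the triethylsilyl ether, acidic enough to suppress acyl migration from O7 to O8.

Step 14
Reactants: 26 C8 alcohol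
Product: 28 butenolide diene ((5R)-3-methyl-5-vinylfuran-2(5H)-one carrying the cyclohexenylmethyl group at C4), via keto phosphonate 27 (not isolated)
Conditions: Dess–Martin periodinane, NaHCO3, CH2Cl2, 0 °C; then LiCl, i-Pr2NEt, MeCN, 0 °C
Reagents that add atoms: none
Why: Dess–Martin oxidation gives the C8 ketone, and intramolecular Horner–Wadsworth–Emmons olefination under Masamune–Roush conditions should close the α-methyl butenolide (C8=C17) with a base weak enough to keep the C7 centre.

Step 15
Reactants: 28 butenolide diene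
Product: 29 (5Z)-bicyclic diene (target without the epoxide oxygen)
Conditions: second-generation Grubbs catalyst RuCl2(=CHPh)(H2IMes)(PCy3) (10 mol%), 1,4-benzoquinone, toluene (1 mM), 80 °C
Reagents that add atoms: none
Why: Ring-closing metathesis between the C6 vinyl group and the 1,1-disubstituted C5 alkene at high dilution; the ten-membered ring should accept only the (Z)-alkene (the cis isomer is the less strained cyclodecene), and the butenolide and the hindered ring alkene should not take part.

Step 16
Reactants: 29 (5Z)-bicyclic diene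
Product: 31 target CNP0220791.2, via bromohydrin 30 (not isolated)
Conditions: N-bromosuccinimide, NaHCO3, THF/H2O (4:1), 0 °C; then Ag2O, THF, rt
Reagents that add atoms: water O
Why: Bromohydrin formation and closure: the isolated C11=C12 alkene should react before the C5=C6 alkene (deactivated by the allylic lactone oxygen) and the butenolide, Markovnikov trans-diaxial (Fürst–Plattner) opening of the α-bromonium ion by water at tertiary C11 should give the 11β-hydroxy-12α-bromide, and silver-assisted displacement with inversion at C12 should close the β-epoxide.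

**Compound list**

1 | 3-[(tert-butyldimethylsilyl)oxy]propanal | O=CCCO[Si](C)(C)C(C)(C)C | starting material
2 | allyl 4-methoxybenzyl ether | C=CCOCc1ccc(OC)cc1 | starting material
3 | (Z)-[3-(4-methoxybenzyloxy)allyl]lithium | [Li]C/C=C\OCc1ccc(OC)cc1 | intermediate
4 | (Z)-[3-(4-methoxybenzyloxy)allyl]bis(isopinocampheyl)borane, isopinocampheyl groups from (+)-α-pinene | COc1ccc(CO/C=C\CB([C@@H]2C[C@@H]3C[C@H]([C@H]2C)C3(C)C)[C@@H]2C[C@@H]3C[C@H]([C@H]2C)C3(C)C)cc1 | intermediate
5 | (3R,4R)-6-[(tert-butyldimethylsilyl)oxy]-3-[(4-methoxybenzyl)oxy]hex-1-en-4-ol | C=C[C@@H](OCc1ccc(OC)cc1)[C@H](O)CCO[Si](C)(C)C(C)(C)C | intermediate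
6 | methyl 2-methyl-3-oxobutanoate | CC(=O)C(C)C(=O)OC | starting material
7 | (3R,4R)-6-[(tert-butyldimethylsilyl)oxy]-3-[(4-methoxybenzyl)oxy]hex-1-en-4-yl 2-methyl-3-oxobutanoate (epimers at the ester α-carbon) | C=C[C@@H](OCc1ccc(OC)cc1)[C@H](OC(=O)C(C)C(C)=O)CCO[Si](C)(C)C(C)(C)C | intermediate
8 | (3R,4R)-6-hydroxy-3-[(4-methoxybenzyl)oxy]hex-1-en-4-yl 2-methyl-3-oxobutanoate | C=C[C@@H](OCc1ccc(OC)cc1)[C@H](OC(=O)C(C)C(C)=O)CCO | intermediate
9 | 2-(triphenylphosphoranylidene)propanal | CC(C=O)=P(c1ccccc1)(c1ccccc1)c1ccccc1 | starting material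
10 | (3R,4R)-3-[(4-methoxybenzyl)oxy]-6-oxohex-1-en-4-yl 2-methyl-3-oxobutanoate | C=C[C@@H](OCc1ccc(OC)cc1)[C@H](OC(=O)C(C)C(C)=O)CC=O | intermediate
11 | (3R,4R,6E)-3-[(4-methoxybenzyl)oxy]-7-methyl-8-oxoocta-1,6-dien-4-yl 2-methyl-3-oxobutanoate | C=C[C@@H](OCc1ccc(OC)cc1)[C@H](OC(=O)C(C)C(C)=O)C/C=C(\C)C=O | intermediate
12 | Michael adduct: 3-acetyl-3-methyl-4-(1-oxopropan-2-yl)-6-[(1R)-1-(4-methoxybenzyloxy)prop-2-enyl]tetrahydro-2H-pyran-2-one (acetyl trans to the C4 arm; H-4 and H-6 cis) | C=C[C@@H](OCc1ccc(OC)cc1)[C@H]1C[C@@H](C(C)C=O)[C@](C)(C(C)=O)C(=O)O1 | intermediate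
13 | aldol: 6-hydroxy-5,8a-dimethyl-3-[(1R)-1-(4-methoxybenzyloxy)prop-2-enyl]-3,4,4a,5,6,7-hexahydro-1H-isochromene-1,8(8aH)-dione (trans-fused) | C=C[C@@H](OCc1ccc(OC)cc1)[C@H]1C[C@H]2C(C)C(O)CC(=O)[C@]2(C)C(=O)O1 | intermediate
14 | enone δ-lactone: (3R)-5,8a-dimethyl-3-[(1R)-1-(4-methoxybenzyloxy)prop-2-enyl]-3,4,4a,5-tetrahydro-1H-isochromene-1,8(8aH)-dione (H-3 and H-4a cis; Me-8a trans to H-4a; C5 epimers) | C=C[C@@H](OCc1ccc(OC)cc1)[C@H]1C[C@H]2C(C)C=CC(=O)[C@]2(C)C(=O)O1 | intermediate
15 | potassium dienolate of 14 (C11=C12–C13=C14–O−) | [K+].C=C[C@@H](OCc1ccc(OC)cc1)[C@H]1C[C@H]2C(C)=CC=C([O-])[C@]2(C)C(=O)O1 | intermediate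
16 | keto lactol: 1-hydroxy-5,8a-dimethyl-3-[(1R)-1-(4-methoxybenzyloxy)prop-2-enyl]-3,4,4a,7-tetrahydro-1H-isochromen-8(8aH)-one (lactol anomers) | C=C[C@@H](OCc1ccc(OC)cc1)[C@H]1C[C@H]2C(C)=CCC(=O)[C@]2(C)C(O)O1 | intermediate
17 | 4-bromo-2-methylbut-1-ene | C=C(C)CCBr | starting material
18 | 3-methylbut-3-enylmagnesium bromide | C=C(C)CC[Mg]Br | intermediate
19 | 2-[(1S)-1-hydroxy-4-methylpent-4-enyl]-3-[(2R,3R)-2-hydroxy-3-(4-methoxybenzyloxy)pent-4-enyl]-2,4-dimethylcyclohex-4-en-1-one (2-methyl trans to H-3) | C=C(C)CC[C@H](O)[C@@]1(C)C(=O)CC=C(C)[C@@H]1C[C@@H](O)[C@H](OCc1ccc(OC)cc1)C=C | intermediate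
20 | 2-[(1S)-1-hydroxy-4-methylpent-4-enyl]-3-[(2R,3R)-3-(4-methoxybenzyloxy)-2-(triethylsilyloxy)pent-4-enyl]-2,4-dimethylcyclohex-4-en-1-one | C=C(C)CC[C@H](O)[C@@]1(C)C(=O)CC=C(C)[C@@H]1C[C@@H](O[Si](CC)(CC)CC)[C@H](OCc1ccc(OC)cc1)C=C | intermediate
21 | (1S)-1-{6-hydroxy-1,3-dimethyl-2-[(2R,3R)-3-(4-methoxybenzyloxy)-2-(triethylsilyloxy)pent-4-enyl]cyclohex-3-enyl}-4-methylpent-4-enyl butanoate (ring hydroxyl axial, trans to the ring 1-methyl; C2 butanoate, C14 alcohol) | C=C(C)CC[C@H](OC(=O)CCC)[C@@]1(C)[C@@H](O)CC=C(C)[C@@H]1C[C@@H](O[Si](CC)(CC)CC)[C@H](OCc1ccc(OC)cc1)C=C | intermediate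
22 | C14 acetate of 21 (C2 butanoate, C14 acetate, C7 PMB ether, C8 triethylsilyl ether) | C=C(C)CC[C@H](OC(=O)CCC)[C@@]1(C)[C@@H](OC(C)=O)CC=C(C)[C@@H]1C[C@@H](O[Si](CC)(CC)CC)[C@H](OCc1ccc(OC)cc1)C=C | intermediate
23 | (7R)-C7 alcohol (22 without the PMB group) | C=C(C)CC[C@H](OC(=O)CCC)[C@@]1(C)[C@@H](OC(C)=O)CC=C(C)[C@@H]1C[C@@H](O[Si](CC)(CC)CC)[C@H](O)C=C | intermediate
24 | 2-(diethoxyphosphoryl)propanoic acid | CCOP(=O)(OCC)C(C)C(=O)O | starting material
25 | C7 2-(diethoxyphosphoryl)propanoate of 23 (C8 triethylsilyl ether) | C=C(C)CC[C@H](OC(=O)CCC)[C@@]1(C)[C@@H](OC(C)=O)CC=C(C)[C@@H]1C[C@@H](O[Si](CC)(CC)CC)[C@H](OC(=O)C(C)P(=O)(OCC)OCC)C=C | intermediate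
26 | (8R)-C8 alcohol (25 without the silyl group) | C=C(C)CC[C@H](OC(=O)CCC)[C@@]1(C)[C@@H](OC(C)=O)CC=C(C)[C@@H]1C[C@@H](O)[C@H](OC(=O)C(C)P(=O)(OCC)OCC)C=C | intermediate
27 | C8 ketone of 26 (keto phosphonate) | C=C(C)CC[C@H](OC(=O)CCC)[C@@]1(C)[C@@H](OC(C)=O)CC=C(C)[C@@H]1CC(=O)[C@H](OC(=O)C(C)P(=O)(OCC)OCC)C=C | intermediate
28 | butenolide diene: (5R)-3-methyl-5-vinylfuran-2(5H)-one bearing at C4 the CH2 group attached to C10 of the cyclohexene (C14 acetate, C1 side chain (1S)-1-(butanoyloxy)-4-methylpent-4-enyl) | C=C(C)CC[C@H](OC(=O)CCC)[C@@]1(C)[C@@H](OC(C)=O)CC=C(C)[C@@H]1CC1=C(C)C(=O)O[C@@H]1C=C | intermediate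
29 | (5Z)-bicyclic diene: 11,12-deoxy target (C11=C12 alkene in place of the epoxide) | CCCC(=O)O[C@H]1CC/C(C)=C\[C@H]2OC(=O)C(C)=C2C[C@H]2C(C)=CC[C@H](OC(C)=O)[C@]12C | intermediate
30 | bromohydrin: 11β-hydroxy-12α-bromo derivative of 29 | CCCC(=O)O[C@H]1CC/C(C)=C\[C@H]2OC(=O)C(C)=C2C[C@H]2[C@@](C)(O)[C@H](Br)C[C@H](OC(C)=O)[C@]12C | intermediate
31 | CNP0220791.2: (1S,2S,5Z,7R,10R,11R,12S,14S)-14-acetoxy-2-butanoyloxy-11,12-epoxybriara-5,8(17)-diene 7,19-lactone | CCCC(=O)O[C@H]1CC/C(C)=C\[C@H]2OC(=O)C(C)=C2C[C@H]2[C@@]3(C)O[C@H]3C[C@H](OC(C)=O)[C@]12C | target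

**Step count and risks**

Total step count: 16. Longest linear sequence: 16 steps (1 or 2 to 31); all other partners are commercial.

Steps most likely to fail:

Step 5. The δ-acyloxy enal may undergo 1,4-elimination of the β-keto carboxylate instead of Michael addition, the s-trans ester geometry needed for lactone closure may slow the addition, or the enolate carbon C1 may be attacked with poor facial selectivity. The fallback is an untethered, catalyst-controlled annulation; it sets out from 5 and comes back at 14. Alcohol 5 is silylated (TBSOTf, 2,6-lutidine) to the bis-silyl ether F1, and the primary silyl ether alone is cleaved (HF·pyridine, 0 °C) to the alcohol F2. Dess–Martin oxidation gives the aldehyde F3, and Wittig reaction with 9 gives the enal F4. F4 and keto ester 6 are joined by a primary-amine-catalysed (the appropriate pseudoenantiomer for F5, 9-amino-9-deoxy-epi-quinine or -quinidine, with trifluoroacetic acid) intermolecular Michael addition and acid-promoted aldol condensation to the cyclohexenone methyl ester F5. Removal of the C8 silyl ether and acid-catalysed lactonisation (HF·pyridine, then p-TsOH, toluene, heat) return to 14, the lactone also serving to separate C1 epimers.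

Step 15. Oligomerisation may outrun closure of the strained ten-membered ring, ruthenium hydrides may isomerise the γ-vinyl butenolide, or an E/Z mixture may form. The fallback closes the ten-membered ring before the butenolide, on the more flexible acyclic diene; it sets out from 25 and comes back at 29. Ring-closing metathesis of 25 (same catalyst, high dilution) gives the macrocyclic phosphonate silyl ether F6, HF·pyridine gives the macrocyclic alcohol F7, Dess–Martin oxidation gives the macrocyclic keto phosphonate F8, and LiCl/i-Pr2NEt closes the butenolide to give 29.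

Step 16. Water may open the bromonium ion from the wrong face, the C14 acetate may take part, or the C5=C6 alkene may compete. The fallback is direct epoxidation, which delivers oxygen to the face the electrophile prefers and is therefore stereocomplementary to the halohydrin route; it sets out from 29 and comes back at 31. Diene 29 is treated with dimethyldioxirane (acetone, −20 °C) or with mCPBA/NaHCO3 (CH2Cl2, 0 °C) to give 31 directly; no new compound is formed (entry F0).

Further compounds
F1 | step 5 | (3R,4R)-4,6-bis[(tert-butyldimethylsilyl)oxy]-3-[(4-methoxybenzyl)oxy]hex-1-ene | C=C[C@@H](OCc1ccc(OC)cc1)[C@H](O[Si](C)(C)C(C)(C)C)CCO[Si](C)(C)C(C)(C)C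
F2 | step 5 | (3R,4R)-3-[(tert-butyldimethylsilyl)oxy]-4-[(4-methoxybenzyl)oxy]hex-5-en-1-ol | C=C[C@@H](OCc1ccc(OC)cc1)[C@H](O[Si](C)(C)C(C)(C)C)CCO
F3 | step 5 | (3R,4R)-3-[(tert-butyldimethylsilyl)oxy]-4-[(4-methoxybenzyl)oxy]hex-5-enal | C=C[C@@H](OCc1ccc(OC)cc1)[C@H](O[Si](C)(C)C(C)(C)C)CC=O
F4 | step 5 | (2E,5R,6R)-5-[(tert-butyldimethylsilyl)oxy]-6-[(4-methoxybenzyl)oxy]-2-methylocta-2,7-dienal | C=C[C@@H](OCc1ccc(OC)cc1)[C@H](O[Si](C)(C)C(C)(C)C)C/C=C(\C)C=O
F5 | step 5 | methyl 1,5-dimethyl-2-oxo-6-[(2R,3R)-2-[(tert-butyldimethylsilyl)oxy]-3-(4-methoxybenzyloxy)pent-4-enyl]cyclohex-3-ene-1-carboxylate (ester trans to the C6 side chain) | C=C[C@@H](OCc1ccc(OC)cc1)[C@H](O[Si](C)(C)C(C)(C)C)C[C@H]1C(C)C=CC(=O)[C@]1(C)C(=O)OC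
F6 | step 15 | macrocyclic (5Z)-diene with C7 2-(diethoxyphosphoryl)propanoate and C8 triethylsilyl ether | CCCC(=O)O[C@H]1CC/C(C)=C\[C@@H](OC(=O)C(C)P(=O)(OCC)OCC)[C@H](O[Si](CC)(CC)CC)C[C@H]2C(C)=CC[C@H](OC(C)=O)[C@]12C
F7 | step 15 | macrocyclic C8 alcohol (F6 without the silyl group) | CCCC(=O)O[C@H]1CC/C(C)=C\[C@@H](OC(=O)C(C)P(=O)(OCC)OCC)[C@H](O)C[C@H]2C(C)=CC[C@H](OC(C)=O)[C@]12C
F8 | step 15 | macrocyclic C8 keto phosphonate | CCCC(=O)O[C@H]1CC/C(C)=C\[C@@H](OC(=O)C(C)P(=O)(OCC)OCC)C(=O)C[C@H]2C(C)=CC[C@H](OC(C)=O)[C@]12C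
F0 | step 16 | none | none
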